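**Slow supply.** The starting material gives the intermediate slowly, with a lifetime of 19.6 h counting this step by itself, and these flasks differ in when the first nucleophile meets that stream.

    starting material + protic impurity → quenched substrate (k1 = 9.4 M⁻¹ h⁻¹)
    intermediate → solvolysis product (k2 = 0.29 h⁻¹)
    first nucleophile → decomposed reagent (k3 = 0.084 h⁻¹)
    starting material + target → side product (k4 = 0.0087 M⁻¹ h⁻¹)
    starting material → intermediate (k5 = 0.051 h⁻¹)
    second nucleophile + intermediate → other capture product (k6 = 1.7 M⁻¹ h⁻¹)
    first nucleophile + intermediate → target (k7 = 2.3 M⁻¹ h⁻¹)

common to all: second nucleophile 1.20 equiv; protic impurity 0.0400 M; time 4.0 d
- Monday's: starting material 0.40 M; first nucleophile 0.500 equiv (fed, over 40 h); all else is in the flask from the start; the feed brings no volume worth counting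
- Thursday's: starting material 0.40 M; first nucleophile 0.500 equiv; everything together at the start
- Saturday's: starting material 0.40 M; first nucleophile 0.500 equiv (in portions, 3, over 40 h); first portion at the start, last at 40 h
- Sunday's: starting material 0.40 M (fed, over 40 h); first nucleophile 0.500 equiv; all else is in the flask from the start; the feed brings no volume worth counting

- a species is counted by the starting material in it: one side product counts as two
- run time (Monday's): 4.0 d

- which flask leads in share of target in target plus other capture product ("all alike" within 1.5 percentage points) (Monday's / Thursday's / Saturday's / Sunday's / all alike)
- share of target in target plus other capture product at the end, Monday's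
- share of target in target plus other capture product at the end, Thursday's
- share of target in target plus other capture product at the end, Saturday's
- share of target in target plus other capture product at the end, Sunday's

**Bench rule.** The two nucleophiles here divide the captured intermediate in the ratio r = S·b/d, where b and d are the concentrations of the first and second nucleophile and S is the selectivity factor, the capture constant of the first nucleophile over that of the second, 1.35. The share of target is r over one plus r. At the charged 0.200 M and 0.480 M, r is 0.564, a share of 36.1%.

**Its border.** The rule needs b to last as long as the stream. Yet the first nucleophile decomposes with a lifetime of 11.9 h, and the stream outlasts it by a factor of 1.65, so the charged b overstates what the intermediate meets.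

**Meeting fraction.** We therefore weight b by the stream. For a portion and a starting material present together, the mean fraction of that portion seen by the intermediate is φ, its lifetime over the sum of both lifetimes: 0.378. We hold d at its charge and let capture consume none of the first nucleophile. Thursday's then has r = 0.213, a share of 17.6%.

A portion added later finds less stream, so we multiply r by a mean survival g of the starting material over the addition times. Monday's steady feed has g = 0.426, giving 8.33%. Saturday's portions have g = 0.497, giving 9.57%.

Sunday's reverses the roles: later starting material finds less first nucleophile. We take the first 4.00 h of that feed as lost to the protic impurity, so g = 0.225, giving 4.57%. Our reckoning puts Thursday's first.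

**The forecast.** The forecast also chose Thursday's, with 8.6% for Monday's, 17% for Thursday's, 11.2% for Saturday's and 4.6% for Sunday's, holding that the capture step's first-order dependence on the first nucleophile “rewards having it all in at once”.

**The result.** The flasks give 10.0% for Monday's, 15.1% for Thursday's, 10.1% for Saturday's and 4.39% for Sunday's, so Thursday's leads. Thursday's ends with 0.160 M of decomposed reagent from the 0.200 M charged. Read back through the ratio at charged d, Thursday's share corresponds to a fraction of 0.315, less than our φ of 0.378.

**Less second nucleophile.** With 0.300 equiv of second nucleophile in Thursday's recipe, φ stays 0.378, and r becomes 0.852, a share of 46.0%. The computed flask gives 41.1%.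

The rate constants are made up; the flask was simulated.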